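## Assumption
The target has no stereocentres, so no stereochemical control is needed. The only stereocentres in the route are C1 and C6 of the cyclohexanedione **3**, which are destroyed on aromatisation.

## Retrosynthetic overview
1. Disconnect the depside aryl-ester bond, which is formed last. This gives an acid half (2-OBn, ketal-protected side chain) and a phenol half (free 4-OH).
2. Each half comes from methyl orsellinate. The 2-oxoheptyl chain is added by lateral lithiation of the 6-CH₃ group and acylation with a Weinreb amide.
3. Methyl orsellinate is made by Michael/Dieckmann annulation of methyl acetoacetate with methyl crotonate, then oxidative aromatisation. This is the only ring-forming event, and it comes first.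
4. Regioselective O-alkylation differentiates the H-bonded 2-OH from the more acidic 4-OH on each half.

## Forward route

**Step 1**
Reactants: **1** methyl acetoacetate; **2** methyl (E)-crotonate
Product: **3** methyl 6-methyl-2,4-dioxocyclohexane-1-carboxylate (racemic, mostly enol)
Conditions: NaOMe (2.2 equiv), MeOH, reflux, 16 h; then aq. HCl
Reagents that add atoms: none
Why: Michael addition of the acetoacetate C2 carbanion to crotonate, then Dieckmann closure of the acetyl CH₃ onto the distal ester (net loss of MeOH). This places CO₂Me between a carbonyl and the methyl-bearing carbon, the orsellinate pattern. The two stereocentres are irrelevant because they are lost on aromatisation.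

**Step 2**
Reactants: **3**
Product: **4** methyl orsellinate (methyl 2,4-dihydroxy-6-methylbenzoate)
Conditions: Br₂ (1.0 equiv), CH₂Cl₂, 0 °C→rt, then 40 °C
Reagents that add atoms: none (bromine is lost as HBr)
Why: α-Bromination of the dione enol followed by E1cB loss of HBr and tautomerisation gives the aromatic resorcylate. This is oxidative aromatisation, with exactly 1 equiv Br₂ to avoid ring bromination.

**Step 3**
Reactants: **5** hexanoyl chloride; **6** N,O-dimethylhydroxylamine hydrochloride
Product: **7** N-methoxy-N-methylhexanamide
Conditions: pyridine (2.2 equiv), CH₂Cl₂, 0 °C→rt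
Reagents that add atoms: none beyond reactant 6
Why: Schotten–Baumann-type acylation. The Weinreb amide gives a chelated tetrahedral intermediate that stops at the ketone stage.

**Step 4**
Reactants: **4**
Product: **8** methyl 2-hydroxy-4-methoxy-6-methylbenzoate
Conditions: MeI (1.1 equiv), KHCO₃, DMF, 40 °C
Reagents that add atoms: MeI, CI
Why: The 4-OH is more acidic than the 2-OH, which is H-bonded to the ester C=O. Mild-base alkylation is therefore selective for O-4 (regioselective Williamson ether synthesis).

**Step 5**
Reactants: **8**
Product: **9** methyl 2-(benzyloxy)-4-methoxy-6-methylbenzoate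
Conditions: BnBr, K₂CO₃, n-Bu₄NI (cat.), DMF, 60 °C
Reagents that add atoms: BnBr, BrCc1ccccc1
Why: The chelated 2-OH needs a stronger base and heat to be benzylated; Williamson ether synthesis.

**Step 6**
Reactants: **9**; **7**
Product: **10** methyl 2-(benzyloxy)-4-methoxy-6-(2-oxoheptyl)benzoate
Conditions: LDA (1.1 equiv), THF, −78 °C, 45 min; add **7**, −78→−20 °C; aq. NH₄Cl
Reagents that add atoms: none beyond reactant 7
Why: Lateral lithiation of the ArCH₃ group, which is acidified by the twisted, hindered ortho ester. The benzylic anion is acylated by the Weinreb amide, so no over-addition occurs and the ketone is released only on work-up.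

**Step 7**
Reactants: **10**
Product: **11** methyl 2-(benzyloxy)-4-methoxy-6-[(2-pentyl-1,3-dioxolan-2-yl)methyl]benzoate
Conditions: TMSOCH₂CH₂OTMS (1.5 equiv), TMSOTf (5 mol%), CH₂Cl₂, −78→0 °C
Reagents that add atoms: 1,2-bis(trimethylsiloxy)ethane, C[Si](C)(C)OCCO[Si](C)(C)C
Why: Noyori ketalisation under mild, essentially non-acidic conditions. Masking the ketone prevents enol-lactonisation to an isocoumarin when the acid is activated in step 13.

**Step 8**
Reactants: **11**
Product: **12** 2-(benzyloxy)-4-methoxy-6-[(2-pentyl-1,3-dioxolan-2-yl)methyl]benzoic acid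
Conditions: EtSNa (3 equiv), DMF, 60 °C; then aq. NaH₂PO₄ to pH ≈ 4
Reagents that add atoms: none (the ester methyl group leaves as EtSMe)
Why: SN2 dealkylation at the ester O–CH₃ is insensitive to hindrance at the flanked carbonyl. The aryl methyl ether, benzyl ether and ketal survive at 60 °C, and the mildly acidic work-up keeps the ketal.

**Step 9**
Reactants: **4**
Product: **13** methyl 4-(benzyloxy)-2-hydroxy-6-methylbenzoate
Conditions: BnBr (1.05 equiv), KHCO₃, KI (cat.), DMF, 40 °C
Reagents that add atoms: BnBr, BrCc1ccccc1
Why: Same 4-OH-selective alkylation as step 4, now installing a removable group for the phenol half.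

**Step 10**
Reactants: **13**
Product: **14** methyl 4-(benzyloxy)-2-methoxy-6-methylbenzoate
Conditions: MeI, K₂CO₃, acetone, reflux
Reagents that add atoms: MeI, CI
Why: Williamson methylation of the remaining H-bonded 2-OH.

**Step 11**
Reactants: **14**; **7**
Product: **15** methyl 4-(benzyloxy)-2-methoxy-6-(2-oxoheptyl)benzoate
Conditions: LDA (1.1 equiv), THF, −78 °C; add **7**, −78→−20 °C; aq. NH₄Cl
Reagents that add atoms: none beyond reactant 7
Why: Lateral lithiation/Weinreb acylation, as in step 6.

**Step 12**
Reactants: **15**
Product: **16** methyl 4-hydroxy-2-methoxy-6-(2-oxoheptyl)benzoate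
Conditions: H₂ (1 atm), 10% Pd/C, EtOAc, rt
Reagents that add atoms: none
Why: Hydrogenolysis of the aryl benzyl ether. The dialkyl ketone and aryl ester are untouched, and the ketone needs no protection here because only the phenol is nucleophilic.

**Step 13 (convergent coupling)**
Reactants: **12**; **16**
Product: **17** methyl 4-{[2-(benzyloxy)-4-methoxy-6-((2-pentyl-1,3-dioxolan-2-yl)methyl)benzoyl]oxy}-2-methoxy-6-(2-oxoheptyl)benzoate
Conditions: (i) Ghosez's reagent (1-chloro-N,N,2-trimethylpropenylamine), CH₂Cl₂, 0 °C→rt; (ii) **16**, pyridine, DMAP (cat.), CH₂Cl₂, rt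
Reagents that add atoms: none
Why: The hindered acid is converted to its acid chloride under neutral conditions (no HCl to hurt the ketal or the benzyl ether). The unhindered 4-OH of **16** is then acylated (DMAP-catalysed esterification).

**Step 14**
Reactants: **17**
Product: **18** the 2-hydroxy depside with the ketal still in place (CCCCCC1(Cc2cc(OC)cc(O)c2C(=O)Oc2cc(CC(=O)CCCCC)c(C(=O)OC)c(OC)c2)OCCO1)
Conditions: H₂ (1 atm), 10% Pd/C, EtOAc, rt
Reagents that add atoms: none
Why: Hydrogenolysis of the benzyl ether. The aryl ester, ketal and ketone are stable to neutral hydrogenation.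

**Step 15**
Reactants: **18**
Product: **19** Gustastatin
Conditions: TsOH·H₂O (0.2 equiv), acetone/H₂O (9:1), 40 °C
Reagents that add atoms: water, O
Why: Acid-catalysed ketal hydrolysis and trans-ketalisation to acetone releases the ketone. The chelated 2-hydroxy aryl ester tolerates these mild conditions.

## Compound list
| No. | Name | SMILES | Role |
|---|---|---|---|
| 1 | methyl acetoacetate | CC(=O)CC(=O)OC | starting material |
| 2 | methyl (E)-crotonate | C/C=C/C(=O)OC | starting material |
| 3 | methyl 6-methyl-2,4-dioxocyclohexane-1-carboxylate | COC(=O)C1C(C)CC(=O)CC1=O | intermediate |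
| 4 | methyl orsellinate | COC(=O)c1c(C)cc(O)cc1O | intermediate |
| 5 | hexanoyl chloride | CCCCCC(=O)Cl | starting material |
| 6 | N,O-dimethylhydroxylamine hydrochloride | CONC.Cl | starting material |
| 7 | N-methoxy-N-methylhexanamide | CCCCCC(=O)N(C)OC | intermediate |
| 8 | methyl 2-hydroxy-4-methoxy-6-methylbenzoate | COC(=O)c1c(C)cc(OC)cc1O | intermediate |
| 9 | methyl 2-(benzyloxy)-4-methoxy-6-methylbenzoate | COC(=O)c1c(C)cc(OC)cc1OCc1ccccc1 | intermediate |
| 10 | methyl 2-(benzyloxy)-4-methoxy-6-(2-oxoheptyl)benzoate | CCCCCC(=O)Cc1cc(OC)cc(OCc2ccccc2)c1C(=O)OC | intermediate |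
| 11 | methyl 2-(benzyloxy)-4-methoxy-6-[(2-pentyl-1,3-dioxolan-2-yl)methyl]benzoate | CCCCCC1(Cc2cc(OC)cc(OCc3ccccc3)c2C(=O)OC)OCCO1 | intermediate |
| 12 | 2-(benzyloxy)-4-methoxy-6-[(2-pentyl-1,3-dioxolan-2-yl)methyl]benzoic acid | CCCCCC1(Cc2cc(OC)cc(OCc3ccccc3)c2C(=O)O)OCCO1 | intermediate |
| 13 | methyl 4-(benzyloxy)-2-hydroxy-6-methylbenzoate | COC(=O)c1c(C)cc(OCc2ccccc2)cc1O | intermediate |
| 14 | methyl 4-(benzyloxy)-2-methoxy-6-methylbenzoate | COC(=O)c1c(C)cc(OCc2ccccc2)cc1OC | intermediate |
| 15 | methyl 4-(benzyloxy)-2-methoxy-6-(2-oxoheptyl)benzoate | CCCCCC(=O)Cc1cc(OCc2ccccc2)cc(OC)c1C(=O)OC | intermediate |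
| 16 | methyl 4-hydroxy-2-methoxy-6-(2-oxoheptyl)benzoate | CCCCCC(=O)Cc1cc(O)cc(OC)c1C(=O)OC | intermediate |
| 17 | protected depside (benzyl ether, ketal) | CCCCCC1(Cc2cc(OC)cc(OCc3ccccc3)c2C(=O)Oc2cc(CC(=O)CCCCC)c(C(=O)OC)c(OC)c2)OCCO1 | intermediate |
| 18 | mono-debenzylated ketal depside | CCCCCC1(Cc2cc(OC)cc(O)c2C(=O)Oc2cc(CC(=O)CCCCC)c(C(=O)OC)c(OC)c2)OCCO1 | intermediate |
| 19 | Gustastatin | CCCCCC(=O)Cc1cc(OC)cc(O)c1C(=O)Oc1cc(CC(=O)CCCCC)c(C(=O)OC)c(OC)c1 | target |

## Totals
- **Total steps:** 15.
- **Longest linear sequence:** 10 steps (1→2→4→5→6→7→8→13→14→15). The Weinreb amide (step 3) and the phenol half (steps 9–12) are parallel branches.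

## Three steps most likely to fail
1. **Step 6 (and 11), lateral lithiation/acylation.** Ring lithiation next to the oxygen substituents or proton transfer to the Weinreb amide could compete.
   - Fallback: brominate the benzylic CH₃ (NBS, AIBN). Alkylate lithiated 2-pentyl-1,3-dithiane with the bromide. Then unmask the dithiane to the ketone, or keep it as the protected ketone on the acid half.
2. **Step 8, thiolate cleavage of the hindered methyl ester.** Competing debenzylation or aryl-OMe cleavage could lower the yield.
   - Fallback: saponify methyl ester **9** first (KOH, ethylene glycol, 160 °C). Then do the lateral acylation on the lithium carboxylate (2 equiv LDA) and ketalise the resulting keto-acid, so no late ester cleavage is needed.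
3. **Step 2, oxidative aromatisation.** Over-bromination of the electron-rich resorcylate or an incomplete elimination could occur.
   - Fallback: make methyl orsellinate by the biomimetic tetraketide route. Acylate the methyl acetoacetate dianion with diketene to give methyl 3,5,7-trioxooctanoate, then cyclise it by intramolecular aldol condensation.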